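**Retrosynthetic overview**
- The two acetates come off to a triol, protected as a silyl ether/acetonide. The Z side-chain alkene is cut by a Wittig disconnection into an α-silyloxy ketone on the ring and a C6 ylide that carries the (S)-carbinol, bought as (S)-α-hydroxy-γ-butyrolactone.
- The ring bond between the quaternary C(Me)(vinyl) carbon and the CH–isopropenyl carbon is disconnected by a Cope [3,3] rearrangement of an (E,E)-germacra-1(10),4-diene whose single stereocentre comes from (S)-carvone.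
- The germacradiene comes from an enol triflate, made by anionic oxy-Cope ring expansion of a 1-isopropenyl-2-methyl-2-vinylcyclohexanol.
- That carbinol is built on (S)-carvone: allylic hydroxylation, reductive aldol, ozonolysis, dehydration, Wittig coupling, isopropenyl Grignard addition.
- Ring order: the carvone six-membered ring is kept, opened to a ten-membered ring (oxy-Cope) and closed again to the final cyclohexane (Cope); the target has no other ring.

Assumption: (S)-(+)-carvone and (S)-α-hydroxy-γ-butyrolactone (made from L-malic acid) are taken as the cheap chiral purchases; where a step gives diastereomers at a centre that is destroyed later, the major isomer drawn is carried on.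

**Route**

Step 1
Reactants: 1 (S)-(+)-carvone
Product: 2 (5S)-5-(3-hydroxyprop-1-en-2-yl)-2-methylcyclohex-2-en-1-one
Conditions: SeO2 (0.3 equiv), t-BuOOH, CH2Cl2, 25 °C
Reagents that add atoms: selenium dioxide, O=[Se]=O; tert-butyl hydroperoxide, CC(C)(C)OO
Why: Allylic oxidation (ene reaction then [2,3]-sigmatropic shift of the allylseleninic acid) hydroxylates the methyl of the electron-rich isopropenyl group and leaves the electron-poor enone and the C-5 stereocentre alone.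

Step 2
Reactants: 2 (5S)-5-(3-hydroxyprop-1-en-2-yl)-2-methylcyclohex-2-en-1-one
Product: 3 (5S)-5-{3-[(tert-butyldimethylsilyl)oxy]prop-1-en-2-yl}-2-methylcyclohex-2-en-1-one
Conditions: t-BuMe2SiCl, imidazole, DMF, 25 °C
Reagents that add atoms: tert-butyldimethylsilyl chloride, CC(C)(C)[Si](C)(C)Cl
Why: Standard silylation of the primary allylic alcohol gives an ether that survives hydride, Grignard, KH and palladium steps.

Step 3
Reactants: 3 (5S)-5-{3-[(tert-butyldimethylsilyl)oxy]prop-1-en-2-yl}-2-methylcyclohex-2-en-1-one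
Product: 5 (2S,5S)-5-{3-[(tert-butyldimethylsilyl)oxy]prop-1-en-2-yl}-2-(1-hydroxyethyl)-2-methylcyclohexan-1-one, via lithium enolate 4 (not isolated)
Conditions: LiBH(s-Bu)3, THF, −78 °C; then CH3CHO, −78 °C; then H2O
Reagents that add atoms: acetaldehyde, CC=O
Why: Conjugate hydride reduction gives the regiodefined enolate, whose aldol addition (reductive aldol) takes place axially on the face cis to the C-5 chain; the new quaternary centre and the carbinol epimers are erased in steps 12 and 5.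

Step 4
Reactants: 5 (2S,5S)-5-{3-[(tert-butyldimethylsilyl)oxy]prop-1-en-2-yl}-2-(1-hydroxyethyl)-2-methylcyclohexan-1-one
Product: 6 (2S,5S)-5-{[(tert-butyldimethylsilyl)oxy]acetyl}-2-(1-hydroxyethyl)-2-methylcyclohexan-1-one
Conditions: O3, CH2Cl2–MeOH, −78 °C; then Me2S, −78 → 25 °C
Reagents that add atoms: ozone, [O-][O+]=O
Why: Ozonolysis of the only C=C bond in the molecule gives the α-silyloxy ketone under neutral conditions that do not touch the β-hydroxy ketone.

Step 5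
Reactants: 6 (2S,5S)-5-{[(tert-butyldimethylsilyl)oxy]acetyl}-2-(1-hydroxyethyl)-2-methylcyclohexan-1-one
Product: 7 (2S,5S)-5-{[(tert-butyldimethylsilyl)oxy]acetyl}-2-ethenyl-2-methylcyclohexan-1-one
Conditions: Burgess reagent (MeO2CN–SO2–NEt3 inner salt), toluene, 70 °C
Reagents that add atoms: none
Why: Burgess syn-elimination can only take a methyl hydrogen because the other neighbour is quaternary, so the vinyl group forms regiospecifically without base-induced retro-aldol.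

Step 6
Reactants: 8 (S)-α-hydroxy-γ-butyrolactone
Product: 9 (3S)-4-methylpentane-1,3,4-triol
Conditions: MeMgBr (4 equiv), THF, 0 → 25 °C; then H2O
Reagents that add atoms: methylmagnesium bromide, C[Mg]Br
Why: Double Grignard addition to the lactone carbonyl builds the tertiary carbinol; the bought stereocentre is not touched.

Step 7
Reactants: 9 (3S)-4-methylpentane-1,3,4-triol
Product: 10 2-[(4S)-2,2,5,5-tetramethyl-1,3-dioxolan-4-yl]ethan-1-ol
Conditions: Me2C(OMe)2, pyridinium p-toluenesulfonate (cat.), acetone, 25 °C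
Reagents that add atoms: 2,2-dimethoxypropane, COC(C)(C)OC
Why: Acid-catalysed transketalisation under equilibrating conditions favours the five-membered dioxolane on the 1,2-diol and leaves the primary alcohol free.

Step 8
Reactants: 10 2-[(4S)-2,2,5,5-tetramethyl-1,3-dioxolan-4-yl]ethan-1-ol
Product: 11 (4S)-4-(2-iodoethyl)-2,2,5,5-tetramethyl-1,3-dioxolane
Conditions: I2, PPh3, imidazole, CH2Cl2, 0 → 25 °C
Reagents that add atoms: iodine, [I][I]
Why: Appel-type (Garegg–Samuelsson) iodination of the primary alcohol; imidazole buffers the acid so the acetonide survives.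

Step 9
Reactants: 11 (4S)-4-(2-iodoethyl)-2,2,5,5-tetramethyl-1,3-dioxolane
Product: 12 triphenyl{2-[(4S)-2,2,5,5-tetramethyl-1,3-dioxolan-4-yl]ethyl}phosphonium iodide
Conditions: PPh3, MeCN, 80 °C
Reagents that add atoms: triphenylphosphine, c1ccccc1P(c1ccccc1)c1ccccc1
Why: SN2 quaternisation of an unhindered primary iodide; the oxygen sits γ to the future ylide carbon, so no β-elimination can follow.

Step 10
Reactants: 12 triphenyl{2-[(4S)-2,2,5,5-tetramethyl-1,3-dioxolan-4-yl]ethyl}phosphonium iodide; 7 (2S,5S)-5-{[(tert-butyldimethylsilyl)oxy]acetyl}-2-ethenyl-2-methylcyclohexan-1-one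
Product: 14 (2S,5S)-5-{(2Z)-1-[(tert-butyldimethylsilyl)oxy]-4-[(4S)-2,2,5,5-tetramethyl-1,3-dioxolan-4-yl]but-2-en-2-yl}-2-ethenyl-2-methylcyclohexan-1-one, via phosphorus ylide 13 (not isolated)
Conditions: 12, KN(SiMe3)2, THF, −78 °C; then 7, −78 → 0 °C
Reagents that add atoms: none
Why: Wittig reaction of a salt-free unstabilised ylide with an α-oxygenated ketone places the CH2O group cis to the new chain (Z); the ring ketone, flanked by a quaternary carbon, is too hindered to compete.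

Step 11
Reactants: 14 (2S,5S)-5-{(2Z)-1-[(tert-butyldimethylsilyl)oxy]-4-[(4S)-2,2,5,5-tetramethyl-1,3-dioxolan-4-yl]but-2-en-2-yl}-2-ethenyl-2-methylcyclohexan-1-one
Product: 15 (1R,2S,5S)-5-{(2Z)-1-[(tert-butyldimethylsilyl)oxy]-4-[(4S)-2,2,5,5-tetramethyl-1,3-dioxolan-4-yl]but-2-en-2-yl}-2-ethenyl-2-methyl-1-(prop-1-en-2-yl)cyclohexan-1-ol
Conditions: CH2=C(CH3)MgBr, THF, −78 → 0 °C; then H2O
Reagents that add atoms: isopropenylmagnesium bromide, CC(=C)[Mg]Br
Why: Grignard 1,2-addition from the face opposite the axial vinyl group (axial attack) gives the 1,2-trans-dialkenyl carbinol needed for a chair oxy-Cope; this substrate-controlled centre is erased in step 12.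

Step 12
Reactants: 15 (1R,2S,5S)-5-{(2Z)-1-[(tert-butyldimethylsilyl)oxy]-4-[(4S)-2,2,5,5-tetramethyl-1,3-dioxolan-4-yl]but-2-en-2-yl}-2-ethenyl-2-methyl-1-(prop-1-en-2-yl)cyclohexan-1-ol
Product: 18 (1Z,5E,9S)-9-{(2Z)-1-[(tert-butyldimethylsilyl)oxy]-4-[(4S)-2,2,5,5-tetramethyl-1,3-dioxolan-4-yl]but-2-en-2-yl}-2,6-dimethylcyclodeca-1,5-dien-1-yl trifluoromethanesulfonate, via potassium alkoxide 16 (not isolated), via potassium dienolate 17 (not isolated)
Conditions: KH, 18-crown-6, THF, 0 → 40 °C; then PhNTf2, −78 → 0 °C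
Reagents that add atoms: N-phenylbis(trifluoromethanesulfonimide), FC(F)(F)S(=O)(=O)N(c1ccccc1)S(=O)(=O)C(F)(F)F
Why: Anionic oxy-Cope [3,3]-sigmatropic rearrangement through a chair transition state with both alkenyl groups equatorial opens the ring to the ring-trans cyclodecadienolate, which is O-triflated in the same flask; only the carvone-derived ring stereocentre remains.

Step 13
Reactants: 18 (1Z,5E,9S)-9-{(2Z)-1-[(tert-butyldimethylsilyl)oxy]-4-[(4S)-2,2,5,5-tetramethyl-1,3-dioxolan-4-yl]but-2-en-2-yl}-2,6-dimethylcyclodeca-1,5-dien-1-yl trifluoromethanesulfonate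
Product: 20 tert-butyl({(2Z)-2-[(1S,3R,4R)-4-ethenyl-4-methyl-3-(prop-1-en-2-yl)cyclohexyl]-4-[(4S)-2,2,5,5-tetramethyl-1,3-dioxolan-4-yl]but-2-en-1-yl}oxy)dimethylsilane, via germacradiene 19 (not isolated)
Conditions: Pd(OAc)2 (5 mol %), PPh3, Et3N, HCO2H, DMF, 50 °C; then toluene, 110 °C
Reagents that add atoms: none
Why: Zerovalent palladium and formate replace the triflate by hydrogen with retention of geometry, and the resulting (E,E)-germacra-1(10),4-diene undergoes the Cope [3,3]-sigmatropic rearrangement through a chair–chair transition state with the side chain equatorial; this forms the ring bond and sets the quaternary centre and its neighbour (the germacrene A to β-elemene course).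

Step 14
Reactants: 20 tert-butyl({(2Z)-2-[(1S,3R,4R)-4-ethenyl-4-methyl-3-(prop-1-en-2-yl)cyclohexyl]-4-[(4S)-2,2,5,5-tetramethyl-1,3-dioxolan-4-yl]but-2-en-1-yl}oxy)dimethylsilane
Product: 21 (2Z,5S)-2-[(1S,3R,4R)-4-ethenyl-4-methyl-3-(prop-1-en-2-yl)cyclohexyl]-6-methylhept-2-ene-1,5,6-triol
Conditions: 1 M aq. HCl, THF, 25 °C
Reagents that add atoms: none
Why: Mild aqueous acid hydrolyses the silyl ether and the acetonide together without touching the 1,1-disubstituted alkenes.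

Step 15
Reactants: 21 (2Z,5S)-2-[(1S,3R,4R)-4-ethenyl-4-methyl-3-(prop-1-en-2-yl)cyclohexyl]-6-methylhept-2-ene-1,5,6-triol
Product: 22 (2Z,5S)-5-acetoxy-2-[(1S,3R,4R)-4-ethenyl-4-methyl-3-(prop-1-en-2-yl)cyclohexyl]-6-hydroxy-6-methylhept-2-en-1-yl acetate (CNP0274217.2)
Conditions: Ac2O, pyridine, 4-(dimethylamino)pyridine (cat.), CH2Cl2, 0 → 25 °C
Reagents that add atoms: acetic anhydride, CC(=O)OC(C)=O
Why: Acylation takes the primary and secondary hydroxyls and leaves the hindered tertiary alcohol free.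

**Compound list**
1 | (S)-(+)-carvone, (5S)-2-methyl-5-(prop-1-en-2-yl)cyclohex-2-en-1-one | CC1=CC[C@@H](CC1=O)C(C)=C | starting material
2 | (5S)-5-(3-hydroxyprop-1-en-2-yl)-2-methylcyclohex-2-en-1-one | CC1=CC[C@@H](CC1=O)C(=C)CO | intermediate
3 | (5S)-5-{3-[(tert-butyldimethylsilyl)oxy]prop-1-en-2-yl}-2-methylcyclohex-2-en-1-one | CC1=CC[C@@H](CC1=O)C(=C)CO[Si](C)(C)C(C)(C)C | intermediate
4 | lithium (5S)-5-{3-[(tert-butyldimethylsilyl)oxy]prop-1-en-2-yl}-2-methylcyclohex-1-en-1-olate | [Li+].CC1=C([O-])C[C@H](CC1)C(=C)CO[Si](C)(C)C(C)(C)C | intermediate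
5 | (2S,5S)-5-{3-[(tert-butyldimethylsilyl)oxy]prop-1-en-2-yl}-2-(1-hydroxyethyl)-2-methylcyclohexan-1-one (hydroxyethyl cis to the C-5 chain; both carbinol epimers) | CC(O)[C@]1(C)CC[C@H](C(=C)CO[Si](C)(C)C(C)(C)C)CC1=O | intermediate
6 | (2S,5S)-5-{[(tert-butyldimethylsilyl)oxy]acetyl}-2-(1-hydroxyethyl)-2-methylcyclohexan-1-one | CC(O)[C@]1(C)CC[C@H](C(=O)CO[Si](C)(C)C(C)(C)C)CC1=O | intermediate
7 | (2S,5S)-5-{[(tert-butyldimethylsilyl)oxy]acetyl}-2-ethenyl-2-methylcyclohexan-1-one | C=C[C@]1(C)CC[C@H](C(=O)CO[Si](C)(C)C(C)(C)C)CC1=O | intermediate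
8 | (S)-α-hydroxy-γ-butyrolactone, (3S)-3-hydroxyoxolan-2-one | O[C@H]1CCOC1=O | starting material
9 | (3S)-4-methylpentane-1,3,4-triol | OCC[C@H](O)C(C)(C)O | intermediate
10 | 2-[(4S)-2,2,5,5-tetramethyl-1,3-dioxolan-4-yl]ethan-1-ol | OCC[C@@H]1OC(C)(C)OC1(C)C | intermediate
11 | (4S)-4-(2-iodoethyl)-2,2,5,5-tetramethyl-1,3-dioxolane | ICC[C@@H]1OC(C)(C)OC1(C)C | intermediate
12 | triphenyl{2-[(4S)-2,2,5,5-tetramethyl-1,3-dioxolan-4-yl]ethyl}phosphonium iodide | [I-].c1ccccc1[P+](c1ccccc1)(c1ccccc1)CC[C@@H]1OC(C)(C)OC1(C)C | intermediate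
13 | triphenyl{2-[(4S)-2,2,5,5-tetramethyl-1,3-dioxolan-4-yl]ethylidene}-λ5-phosphane | c1ccccc1P(c1ccccc1)(c1ccccc1)=CC[C@@H]1OC(C)(C)OC1(C)C | intermediate
14 | (2S,5S)-5-{(2Z)-1-[(tert-butyldimethylsilyl)oxy]-4-[(4S)-2,2,5,5-tetramethyl-1,3-dioxolan-4-yl]but-2-en-2-yl}-2-ethenyl-2-methylcyclohexan-1-one | C=C[C@]1(C)CC[C@H](/C(=C/C[C@@H]2OC(C)(C)OC2(C)C)CO[Si](C)(C)C(C)(C)C)CC1=O | intermediate
15 | (1R,2S,5S)-5-{(2Z)-1-[(tert-butyldimethylsilyl)oxy]-4-[(4S)-2,2,5,5-tetramethyl-1,3-dioxolan-4-yl]but-2-en-2-yl}-2-ethenyl-2-methyl-1-(prop-1-en-2-yl)cyclohexan-1-ol (vinyl and isopropenyl trans) | C=C[C@]1(C)CC[C@H](/C(=C/C[C@@H]2OC(C)(C)OC2(C)C)CO[Si](C)(C)C(C)(C)C)C[C@@]1(O)C(C)=C | intermediate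
16 | potassium (1R,2S,5S)-5-{(2Z)-1-[(tert-butyldimethylsilyl)oxy]-4-[(4S)-2,2,5,5-tetramethyl-1,3-dioxolan-4-yl]but-2-en-2-yl}-2-ethenyl-2-methyl-1-(prop-1-en-2-yl)cyclohexan-1-olate | [K+].C=C[C@]1(C)CC[C@H](/C(=C/C[C@@H]2OC(C)(C)OC2(C)C)CO[Si](C)(C)C(C)(C)C)C[C@@]1([O-])C(C)=C | intermediate
17 | potassium (1Z,5E,9S)-9-{(2Z)-1-[(tert-butyldimethylsilyl)oxy]-4-[(4S)-2,2,5,5-tetramethyl-1,3-dioxolan-4-yl]but-2-en-2-yl}-2,6-dimethylcyclodeca-1,5-dien-1-olate | [K+].C/C1=C(/[O-])C[C@@H](/C(=C/C[C@@H]2OC(C)(C)OC2(C)C)CO[Si](C)(C)C(C)(C)C)CC/C(C)=C/CC1 | intermediate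
18 | (1Z,5E,9S)-9-{(2Z)-1-[(tert-butyldimethylsilyl)oxy]-4-[(4S)-2,2,5,5-tetramethyl-1,3-dioxolan-4-yl]but-2-en-2-yl}-2,6-dimethylcyclodeca-1,5-dien-1-yl trifluoromethanesulfonate | C/C1=C(/OS(=O)(=O)C(F)(F)F)C[C@@H](/C(=C/C[C@@H]2OC(C)(C)OC2(C)C)CO[Si](C)(C)C(C)(C)C)CC/C(C)=C/CC1 | intermediate
19 | tert-butyl({(2Z)-2-[(1S,3E,7E)-4,8-dimethylcyclodeca-3,7-dien-1-yl]-4-[(4S)-2,2,5,5-tetramethyl-1,3-dioxolan-4-yl]but-2-en-1-yl}oxy)dimethylsilane ((E,E)-germacra-1(10),4-diene type) | C/C1=C\C[C@@H](/C(=C/C[C@@H]2OC(C)(C)OC2(C)C)CO[Si](C)(C)C(C)(C)C)CC/C(C)=C/CC1 | intermediate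
20 | tert-butyl({(2Z)-2-[(1S,3R,4R)-4-ethenyl-4-methyl-3-(prop-1-en-2-yl)cyclohexyl]-4-[(4S)-2,2,5,5-tetramethyl-1,3-dioxolan-4-yl]but-2-en-1-yl}oxy)dimethylsilane | C=C[C@@]1(C)CC[C@H](/C(=C/C[C@@H]2OC(C)(C)OC2(C)C)CO[Si](C)(C)C(C)(C)C)C[C@@H]1C(=C)C | intermediate
21 | (2Z,5S)-2-[(1S,3R,4R)-4-ethenyl-4-methyl-3-(prop-1-en-2-yl)cyclohexyl]-6-methylhept-2-ene-1,5,6-triol | C=C[C@@]1(C)CC[C@H](/C(=C/C[C@H](O)C(C)(C)O)CO)C[C@@H]1C(=C)C | intermediate
22 | (2Z,5S)-5-acetoxy-2-[(1S,3R,4R)-4-ethenyl-4-methyl-3-(prop-1-en-2-yl)cyclohexyl]-6-hydroxy-6-methylhept-2-en-1-yl acetate | C=C[C@@]1(C)CC[C@H](/C(=C/C[C@H](OC(C)=O)C(C)(C)O)COC(C)=O)C[C@@H]1C(=C)C | target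

**Count**
Total: 15 steps. Longest linear sequence: 11 steps (1 to 22 through steps 1–5 and 10–15); the branch 8 to 12 is 4 steps.

**Steps most likely to fail, with fallbacks**

Step 10. The Z/E ratio with a ketone that is branched on its other side is not assured, and the basic ylide may enolise the ketone toward C-5, the only bought ring stereocentre. The fallback is a two-stage Horner–Wittig olefination with separation of diastereomers. It sets out from 11, which is heated with ethyl diphenylphosphinite (Arbuzov reaction) to give diphenyl{2-[(4S)-2,2,5,5-tetramethyl-1,3-dioxolan-4-yl]ethyl}phosphine oxide F1. Its lithio derivative (n-BuLi, THF, −78 °C) adds to the side-chain carbonyl of 7 to give the β-hydroxy phosphine oxide (2S,5S)-5-{1-[(tert-butyldimethylsilyl)oxy]-3-(diphenylphosphoryl)-2-hydroxy-4-[(4S)-2,2,5,5-tetramethyl-1,3-dioxolan-4-yl]butan-2-yl}-2-ethenyl-2-methylcyclohexan-1-one F2. The diastereomer that leads to the Z alkene is purified and eliminated stereospecifically (NaH, DMF), which comes back to the route at 14.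

Step 11. The bulky Grignard reagent may add in part from the equatorial side, giving the cis-dialkenyl carbinol, which would lead to the wrong alkene geometry in the ten-membered ring. The fallback builds the isopropenyl carbinol in three operations from a small linear nucleophile, which strongly prefers axial attack. It sets out from 14: HC≡CMgBr gives (1R,2S,5S)-5-{(2Z)-1-[(tert-butyldimethylsilyl)oxy]-4-[(4S)-2,2,5,5-tetramethyl-1,3-dioxolan-4-yl]but-2-en-2-yl}-2-ethenyl-1-ethynyl-2-methylcyclohexan-1-ol F3. Hydration of the alkyne with Ph3PAuCl/AgOTf in wet methanol gives 1-[(1S,2S,5S)-5-{(2Z)-1-[(tert-butyldimethylsilyl)oxy]-4-[(4S)-2,2,5,5-tetramethyl-1,3-dioxolan-4-yl]but-2-en-2-yl}-2-ethenyl-1-hydroxy-2-methylcyclohexyl]ethan-1-one F4. Methylenation with Ph3P=CH2 then comes back to the route at 15.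

Step 12. The alkoxide may fragment instead of rearranging, or the hindered tetrasubstituted enolate may resist O-triflation in the same flask. The fallback separates the two events and activates the carbonyl electrophilically instead of trapping the enolate. It sets out from 15: the KH/18-crown-6 rearrangement is run alone and quenched cold with aqueous NH4Cl to isolate (5E,9S)-9-{(2Z)-1-[(tert-butyldimethylsilyl)oxy]-4-[(4S)-2,2,5,5-tetramethyl-1,3-dioxolan-4-yl]but-2-en-2-yl}-2,6-dimethylcyclodec-5-en-1-one F5. Tf2O with 2,6-di-tert-butyl-4-methylpyridine in CH2Cl2 then gives the more substituted enol triflate, coming back to the route at 18; the ring-trans geometry of the new double bond would have to be confirmed before step 13.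

**Further compounds**
F1 | step 10 | diphenyl{2-[(4S)-2,2,5,5-tetramethyl-1,3-dioxolan-4-yl]ethyl}phosphine oxide | O=P(c1ccccc1)(c1ccccc1)CC[C@@H]1OC(C)(C)OC1(C)C
F2 | step 10 | (2S,5S)-5-{1-[(tert-butyldimethylsilyl)oxy]-3-(diphenylphosphoryl)-2-hydroxy-4-[(4S)-2,2,5,5-tetramethyl-1,3-dioxolan-4-yl]butan-2-yl}-2-ethenyl-2-methylcyclohexan-1-one | C=C[C@]1(C)CC[C@H](C(O)(CO[Si](C)(C)C(C)(C)C)C(C[C@@H]2OC(C)(C)OC2(C)C)P(=O)(c2ccccc2)c2ccccc2)CC1=O
F3 | step 11 | (1R,2S,5S)-5-{(2Z)-1-[(tert-butyldimethylsilyl)oxy]-4-[(4S)-2,2,5,5-tetramethyl-1,3-dioxolan-4-yl]but-2-en-2-yl}-2-ethenyl-1-ethynyl-2-methylcyclohexan-1-ol | C=C[C@]1(C)CC[C@H](/C(=C/C[C@@H]2OC(C)(C)OC2(C)C)CO[Si](C)(C)C(C)(C)C)C[C@@]1(O)C#C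
F4 | step 11 | 1-[(1S,2S,5S)-5-{(2Z)-1-[(tert-butyldimethylsilyl)oxy]-4-[(4S)-2,2,5,5-tetramethyl-1,3-dioxolan-4-yl]but-2-en-2-yl}-2-ethenyl-1-hydroxy-2-methylcyclohexyl]ethan-1-one | C=C[C@]1(C)CC[C@H](/C(=C/C[C@@H]2OC(C)(C)OC2(C)C)CO[Si](C)(C)C(C)(C)C)C[C@@]1(O)C(C)=O
F5 | step 12 | (5E,9S)-9-{(2Z)-1-[(tert-butyldimethylsilyl)oxy]-4-[(4S)-2,2,5,5-tetramethyl-1,3-dioxolan-4-yl]but-2-en-2-yl}-2,6-dimethylcyclodec-5-en-1-one (C-2 epimers) | O=C1C[C@@H](/C(=C/C[C@@H]2OC(C)(C)OC2(C)C)CO[Si](C)(C)C(C)(C)C)CC/C(C)=C/CCC1C
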